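| flask | substrate | coupling partner | base | temperature | remark | time |
|---|---|---|---|---|---|---|
| gamma | 0.50 M | 0.25 M | 0.15 M | −15 °C | run made earlier |  |
| zeta | 0.36 M | 1 M | 0.15 M | 12 °C | run made earlier |  |
| teal | 0.25 M | 0.300 M | 0.150 M | 5 °C |  | 1.0 h |
| blue | 0.15 M | 0.600 M | 0.150 M | 5 °C |  | 1.0 h |
| grey | 0.50 M | 1.50 M | 0.150 M | 35 °C |  | 1.0 h |
| violet | 0.50 M | 1.00 M | 0.150 M | −10 °C |  | 1.0 h |
| red | 0.50 M | 1.00 M | 0.150 M | 5 °C |  | 1.0 h |

| run | time / min | product / % | substrate / % |
|---|---|---|---|
| gamma | 8.00 | 0 | 99.4 |
| gamma | 20.0 | 0.9 | 99.0 |
| gamma | 50.0 | 0.6 | 98.5 |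
| gamma | 120 | 2.3 | 96.1 |
| zeta | 3.00 | 4.3 | 96.1 |
| zeta | 8.00 | 12.0 | 88.4 |
| zeta | 20.0 | 26.4 | 74.4 |
| zeta | 40.0 | 46.0 | 53.6 |

(scatter of a reading: 0.5 percentage points)

* all flasks from highest to lowest amount of product, in percent of the substrate charged, at 1.0 h (teal / blue / grey / violet / red)
* the amount of product, in percent of the substrate charged of the flask you put first, at 1.0 h
* the amount of product, in percent of the substrate charged of the flask you put last, at 1.0 h

- what was read earlier has a scatter of 0.5 percentage points, one standard deviation
- a reading or a percentage of product counts all its forms, free or not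

1. I started from two rate constants, one from each earlier run, taking first order in substrate and in coupling partner. In zeta, substrate fell to 53.6% in 40.0 min at 1 M, which reads 0.0156 /M/min. In gamma, 96.1% after 120 min at 0.25 M reads 0.00133 /M/min. This reading is rough: substrate had lost 3.90%, and a reading scatters by 0.5 percentage points.

2. Their ratio is 11.8. I took the logarithm of the constant as straight in temperature, so zeta to grey multiplies it by 8.16. That gives 0.127 /M/min at 35 °C.

3. That constant times the hour is 7.63 /M. I called this product of constant and hour the reach. Reach times a concentration compares two times, the hour and the lifetime of substrate.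

4. I assumed one coupling partner per substrate, so grey keeps [coupling partner] at 1.00 M or above. That makes substrate pseudo-first-order, with a lifetime of at most 7.86 min, shorter than the hour. The ratio is 7.63. I reckoned just the remainder: 0.0484% of the substrate.

5. The forecast gave grey > red > blue > teal > violet, with 97% first and 6% last. Of grey it said it “should be essentially complete within minutes”. Its speed-up from zeta's temperature was 10 to 20, and mine was 8.16. My remainder is smaller than the 3.00% between its top figure and complete conversion.

6. The flasks gave grey > red > blue > teal > violet, with 100% first and 10.7% last.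

    substrate + coupling partner + by-product → product + 2 by-product (k = 0.160 /M²/min, Ea = 38.0 kJ/mol)
    substrate + coupling partner → product + by-product (k = 0.00820 /M/min, Ea = 59.0 kJ/mol)
    base + by-product ⇌ salt, settled at all times (K = 410 /M, ΔH = −14.0 kJ/mol)
    crystals ⇌ product, rate k4*(cs4 - [product]) while solid is left; crystals form when [product] > cs4 (solubility = 0.170 M, k = 1.10 /min)
    (constants at 5 °C)

Grey held 0% substrate at 1.00 h, against my remainder of 0.0484%. The neighbour flask is grey with 0.38 M of coupling partner, that is 0.760 equiv. Coupling partner, charged below substrate, is then the limiting reagent, and the ceiling is 76.0% of the substrate charged. Reach times the gap in charges, 0.120 M, gives 0.916. The second-order integral then leaves 13.8% of its coupling partner, so I reckoned 65.5% product. That flask gave 70.2%, with 7.6% of its coupling partner left.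

(The readings were generated by integration with constants of no real substance; scatter was added.)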